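**Retrosynthetic overview**
1. The target (halocynthiaxanthin) is cut at C11'=C12' (Wittig) and C11=C12 (Horner–Wadsworth–Emmons) into a C10 dialdehyde and two C15 end groups; the C8 ketone is unveiled last by MnO2 oxidation of the allylic C8 alcohol, so the base-labile β,γ-epoxy ketone never meets base.
2. Both end groups come from one enol triflate 8: Sonogashira coupling gives the acetylenic half (C6'–C7'≡C8'); carbonylation, Sharpless epoxidation, one-carbon homologation and a Nozaki–Hiyama–Kishi coupling give the epoxy half.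
3. Triflate 8 is made by closing the cyclohexane ring at C1'–C2' (gem-dimethyl carbon to ring CH2) by intramolecular enolate alkylation, with enol triflation in the same flask. The enabling feature is that C6', the ring sp2 carbon that carries the alkyne, can be held as a ketone, which makes C1' an enolate carbon, while C2'H2 flanks the C3' carbinol and is the CH2Cl carbon of (R)-epichlorohydrin.
4. Ring order: the carbocycle first (one batch serves both halves), then the oxirane on the copy destined for the epoxy end.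

Key step: step 4

Assumption: the target is read as all-E (3S,5R,6S,3'R)-halocynthiaxanthin; carotenoid numbering is used (C1–C15 epoxy half, primed numbers acetylenic half), and compounds 3, 9 and 13 are taken as commercial.

**Step 1**
Reactants: 1 2-methylpentan-3-one
Product: 2 N,N-dimethylhydrazone of 2-methylpentan-3-one (C=N isomers)
Conditions: Me2NNH2 (1.5 equiv), AcOH (cat.), EtOH, 80 °C; distillation
Reagents that add atoms: N,N-dimethylhydrazine, CN(C)N
Why: Hydrazone condensation, which should give an aza-enolate precursor that is metalated cleanly on the ethyl side.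

**Step 2**
Reactants: 2 N,N-dimethylhydrazone of 2-methylpentan-3-one; 3 (R)-epichlorohydrin
Product: 5 (6R)-7-chloro-6-hydroxy-2,4-dimethylheptan-3-one (C4 epimers, partly as cyclic hemiketal), via hydrazone 4 (not isolated)
Conditions: LiN(iPr)2 (1.05 equiv), THF, 0 °C; 3, −78 → −20 °C; aq. NH4Cl; then sat. aq. oxalic acid, Et2O, 23 °C
Reagents that add atoms: water, O
Why: Metalated dimethylhydrazone alkylation: the less substituted aza-enolate carbon (future C5') should open the oxirane at its CH2 terminus (future C4'), leaving the carbinol centre (future C3', R) untouched and the chloride in place, and mild hydrolysis returns the ketone.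

**Step 3**
Reactants: 5 (6R)-7-chloro-6-hydroxy-2,4-dimethylheptan-3-one
Product: 6 (6R)-7-chloro-2,4-dimethyl-6-[(triisopropylsilyl)oxy]heptan-3-one (C4 epimers)
Conditions: TIPSOTf (1.1 equiv), 2,6-lutidine, CH2Cl2, −78 → 0 °C
Reagents that add atoms: triisopropylsilyl trifluoromethanesulfonate, CC(C)[Si](C(C)C)(C(C)C)OS(=O)(=O)C(F)(F)F
Why: Silylation of the open-chain secondary alcohol; the bulky triisopropylsilyl group is chosen because it should not migrate to an enolate oxygen in step 4 and is removed by fluoride at the end.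

**Step 4**
Reactants: 6 (6R)-7-chloro-2,4-dimethyl-6-[(triisopropylsilyl)oxy]heptan-3-one
Product: 8 (4R)-2,6,6-trimethyl-4-[(triisopropylsilyl)oxy]cyclohex-1-en-1-yl trifluoromethanesulfonate, via ketone 7 (not isolated)
Conditions: KN(SiMe3)2 (1.1 equiv), THF, −78 → 23 °C; then KN(SiMe3)2 (1.2 equiv), −78 °C; PhNTf2 (1.3 equiv), −78 → 23 °C
Reagents that add atoms: N-phenylbis(trifluoromethanesulfonimide), O=S(=O)(N(c1ccccc1)S(=O)(=O)C(F)(F)F)C(F)(F)F
Why: The base converts 6 into its potassium enolates, and the tetrasubstituted enolate on the isopropyl side (C1'=C6') displaces the primary chloride at C2' in an intramolecular SN2 reaction to give ketone 7; the second portion of base then removes the only remaining α-hydrogen (C5'–H) and PhNTf2 sulfonylates the enolate oxygen to give 8. The closest known reaction types are the intramolecular C-alkylation of ketone enolates by tethered primary halides, which routinely builds α-quaternary cyclohexanones, and the enol triflation of 2,2,6-trisubstituted cyclohexanones. The cyclohexane ring closes in the 6-(enolendo)-exo-tet mode at C1'–C2'. No stereocentre is created: C3' (R) is carried over from (R)-epichlorohydrin because neither C–C bond formation touches it, and the stereorandom C5' centre becomes sp2 in the triflate. The step needs site selectivity between the two enolates and carbon over oxygen alkylation: the C5' enolate can close only a cyclobutane (4-exo-tet) and should return to the C1' enolate by proton exchange with HN(SiMe3)2 and unreacted ketone, and C-alkylation by a primary halide is the normal outcome for six-membered closure. The triflate regiochemistry is fixed because C1' is quaternary after the ring closure.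

**Step 5**
Reactants: 8 enol triflate; 9 (2E)-3-methylpent-2-en-4-yn-1-ol
Product: 10 (2E)-3-methyl-5-{(4R)-2,6,6-trimethyl-4-[(triisopropylsilyl)oxy]cyclohex-1-en-1-yl}pent-2-en-4-yn-1-ol
Conditions: Pd(PPh3)4 (5 mol%), CuI (10 mol%), i-Pr2NH, DMF, 23–50 °C
Reagents that add atoms: none
Why: Sonogashira coupling of a hindered cyclohexenyl triflate with a terminal enyne, which should install the C6'–C7'≡C8' unit with the 9'E geometry of 9 retained.

**Step 6**
Reactants: 10 dienynol
Product: 12 [(2E)-3-methyl-5-{(4R)-2,6,6-trimethyl-4-[(triisopropylsilyl)oxy]cyclohex-1-en-1-yl}pent-2-en-4-yn-1-yl]triphenylphosphonium bromide, via allylic bromide 11 (not isolated)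
Conditions: CBr4 (1.1 equiv), PPh3 (2.3 equiv), CH2Cl2, 0 → 23 °C; precipitation from Et2O
Reagents that add atoms: carbon tetrabromide, BrC(Br)(Br)Br; triphenylphosphine, c1ccc(cc1)P(c1ccccc1)c1ccccc1
Why: Appel bromination of the primary allylic alcohol followed by quaternisation of the excess phosphine in the same pot, under neutral conditions that keep the silyl ether.

**Step 7**
Reactants: 12 C15 phosphonium bromide; 13 (2E,4E,6E)-2,7-dimethylocta-2,4,6-trienedial
Product: 14 (2E,4E,6E,8E,10E)-2,7,11-trimethyl-13-{(4R)-2,6,6-trimethyl-4-[(triisopropylsilyl)oxy]cyclohex-1-en-1-yl}trideca-2,4,6,8,10-pentaen-12-ynal (C25 aldehyde)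
Conditions: NaOMe (1.1 equiv), 13 (2.5 equiv), CH2Cl2/MeOH, 0 → 23 °C; then heptane, 80 °C, dark
Reagents that add atoms: none
Why: Wittig olefination forming C11'=C12'; excess dialdehyde should favour mono-condensation, and the hindered 11'Z isomer is expected to relax thermally to 11'E.

**Step 8**
Reactants: 8 enol triflate
Product: 15 methyl (4R)-2,6,6-trimethyl-4-[(triisopropylsilyl)oxy]cyclohex-1-ene-1-carboxylate
Conditions: Pd(OAc)2 (5 mol%), dppp (6 mol%), CO (1 atm), MeOH, Et3N, DMF, 70 °C
Reagents that add atoms: carbon monoxide, [C-]#[O+]; methanol, CO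
Why: Palladium-catalysed methoxycarbonylation of an enol triflate, which introduces C7 on the second copy of the ring.

**Step 9**
Reactants: 15 methyl ester
Product: 16 {(4R)-2,6,6-trimethyl-4-[(triisopropylsilyl)oxy]cyclohex-1-en-1-yl}methanol
Conditions: i-Bu2AlH (2.5 equiv), CH2Cl2, −78 → 0 °C; aq. Rochelle salt
Reagents that add atoms: none
Why: 1,2-Reduction of the unsaturated ester to the primary allylic alcohol needed for directed epoxidation.

**Step 10**
Reactants: 16 allylic alcohol
Product: 17 {(1R,4S,6R)-2,2,6-trimethyl-4-[(triisopropylsilyl)oxy]-7-oxabicyclo[4.1.0]heptan-1-yl}methanol (epoxide anti to the silyloxy group)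
Conditions: Ti(OiPr)4 (20 mol%), D-(−)-diethyl tartrate (24 mol%), t-BuOOH (2 equiv, decane), 4 Å MS, CH2Cl2, −20 °C
Reagents that add atoms: tert-butyl hydroperoxide, CC(C)(C)OO
Why: Sharpless asymmetric epoxidation: with the CH2OH group drawn at the lower right, the D-tartrate catalyst should deliver oxygen to the face of C5=C6 opposite the C3 silyloxy group, setting C5 (R) and C6 (S) of the target by reagent control.

**Step 11**
Reactants: 17 epoxy alcohol
Product: 18 (1S,4S,6R)-2,2,6-trimethyl-4-[(triisopropylsilyl)oxy]-7-oxabicyclo[4.1.0]heptane-1-carbaldehyde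
Conditions: (n-Pr4N)RuO4 (5 mol%), NMO (1.5 equiv), 4 Å MS, CH2Cl2, 23 °C
Reagents that add atoms: none
Why: Ley–Griffith oxidation under neutral conditions; the aldehyde has no α-hydrogen, so the epoxide stereocentres cannot be lost.

**Step 12**
Reactants: 18 epoxy aldehyde
Product: 19 (1S,4S,6R)-1-ethenyl-2,2,6-trimethyl-4-[(triisopropylsilyl)oxy]-7-oxabicyclo[4.1.0]heptane
Conditions: Ph3PCH3Br (1.5 equiv), KN(SiMe3)2 (1.4 equiv), THF, 0 °C; then 18, −78 → 23 °C
Reagents that add atoms: methyltriphenylphosphonium bromide, C[P+](c1ccccc1)(c1ccccc1)c1ccccc1.[Br-]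
Why: Wittig methylenation with the small unstabilised ylide, which adds C8 to the hindered aldehyde.

**Step 13**
Reactants: 19 vinyl epoxide
Product: 21 2-{(1S,4S,6R)-2,2,6-trimethyl-4-[(triisopropylsilyl)oxy]-7-oxabicyclo[4.1.0]heptan-1-yl}ethan-1-ol, via B-alkyl-9-BBN adduct 20 (not isolated)
Conditions: 9-BBN-H (1.5 equiv), THF, 0 → 23 °C; then aq. NaOH, H2O2, 0 °C
Reagents that add atoms: hydrogen peroxide, OO
Why: Anti-Markovnikov hydroboration–oxidation with a bulky dialkylborane, which should place the hydroxyl on C8 and turn C7 into the CH2 group of the target.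

**Step 14**
Reactants: 21 primary alcohol
Product: 22 2-{(1S,4S,6R)-2,2,6-trimethyl-4-[(triisopropylsilyl)oxy]-7-oxabicyclo[4.1.0]heptan-1-yl}acetaldehyde
Conditions: (n-Pr4N)RuO4 (5 mol%), NMO (1.5 equiv), 4 Å MS, CH2Cl2, 0 → 23 °C; used at once
Reagents that add atoms: none
Why: Ley–Griffith oxidation gives the β,γ-epoxy aldehyde without acid or strong base, and it is carried on directly to avoid enolisation.

**Step 15**
Reactants: 23 but-2-yn-1-ol
Product: 24 (but-2-yn-1-yloxy)(tert-butyl)dimethylsilane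
Conditions: TBSCl, imidazole, DMF, 23 °C
Reagents that add atoms: tert-butyldimethylsilyl chloride, CC(C)(C)[Si](C)(C)Cl
Why: Silylation gives a bulky, non-coordinating CH2O substituent that steers the next hydrometalation to the distal alkyne carbon.

**Step 16**
Reactants: 24 silyl ether of but-2-yn-1-ol
Product: 26 tert-butyl{[(2E)-3-iodobut-2-en-1-yl]oxy}dimethylsilane, via alkenylzirconocene chloride 25 (not isolated)
Conditions: Cp2Zr(H)Cl (1.8 equiv), THF, 23 → 50 °C; then I2, THF, 0 °C
Reagents that add atoms: iodine, II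
Why: Syn hydrozirconation with Schwartz reagent, equilibrated so that zirconium sits next to the methyl group, then iodinolysis with retention, which should give the E vinyl iodide.

**Step 17**
Reactants: 26 vinyl iodide silyl ether
Product: 27 (2E)-1-bromo-3-iodobut-2-ene
Conditions: Ph3PBr2 (1.2 equiv), CH2Cl2, 0 → 23 °C
Reagents that add atoms: triphenylphosphine dibromide, BrP(Br)(c1ccccc1)(c1ccccc1)c1ccccc1
Why: Direct conversion of a primary allylic silyl ether into the bromide with the dibromophosphorane, which avoids a separate desilylation.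

**Step 18**
Reactants: 27 allylic bromide
Product: 28 diethyl [(2E)-3-iodobut-2-en-1-yl]phosphonate
Conditions: P(OEt)3 (3 equiv, neat), 100 °C; excess removed in vacuo
Reagents that add atoms: triethyl phosphite, CCOP(OCC)OCC
Why: Michaelis–Arbuzov reaction at the allylic bromide only, since the vinyl iodide cannot undergo SN2 displacement.

**Step 19**
Reactants: 22 β,γ-epoxy aldehyde; 28 iodo phosphonate
Product: 29 diethyl [(2E)-4-hydroxy-3-methyl-5-{(1S,4S,6R)-2,2,6-trimethyl-4-[(triisopropylsilyl)oxy]-7-oxabicyclo[4.1.0]heptan-1-yl}pent-2-en-1-yl]phosphonate (C8 carbinol epimers)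
Conditions: CrCl2 (5 equiv), NiCl2 (2 mol%), DMSO/THF, 23 °C
Reagents that add atoms: none
Why: Nozaki–Hiyama–Kishi coupling forms C8–C9 with retention of the alkene geometry under non-basic conditions that tolerate the phosphonate and the epoxide; the new C8 centre need not be controlled because it is oxidised in step 22.

**Step 20**
Reactants: 29 hydroxy phosphonate; 14 C25 aldehyde
Product: 30 (3S,5R,6S,3'R)-5,6-epoxy-3,3'-bis[(triisopropylsilyl)oxy]-7',8'-didehydro-5,6,7,8-tetrahydro-β,β-caroten-8-ol (C8 epimers)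
Conditions: NaN(SiMe3)2 (2.1 equiv), THF, −78 °C; then 14, −78 → 0 °C
Reagents that add atoms: none
Why: Horner–Wadsworth–Emmons olefination of the alkoxide/allylic phosphonate dianion with the polyenal, which should form C11=C12 with E selectivity while the free C8 alkoxide blocks 1,4-elimination.

**Step 21**
Reactants: 30 bis-silyl ether
Product: 31 (3S,5R,6S,3'R)-5,6-epoxy-7',8'-didehydro-5,6,7,8-tetrahydro-β,β-carotene-3,8,3'-triol (C8 epimers)
Conditions: Bu4NF (4 equiv), THF, 23 °C, dark
Reagents that add atoms: none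
Why: Fluoride desilylation is done before the ketone exists, so the basic fluoride cannot open the epoxide through an enolate.

**Step 22**
Reactants: 31 triol
Product: 32 halocynthiaxanthin, (3S,5R,6S,3'R)-5,6-epoxy-3,3'-dihydroxy-7',8'-didehydro-5,6,7,8-tetrahydro-β,β-caroten-8-one
Conditions: MnO2 (activated, 25 equiv), CH2Cl2, 23 °C, dark
Reagents that add atoms: none
Why: MnO2 oxidation is selective for the allylic, polyene-conjugated C8 alcohol over the two saturated ring carbinols and is neutral, so the β,γ-epoxy ketone should survive.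

**Compound list**
1 | 2-methylpentan-3-one | CCC(=O)C(C)C | starting material
2 | N,N-dimethylhydrazone of 2-methylpentan-3-one | CCC(=NN(C)C)C(C)C | intermediate
3 | (R)-epichlorohydrin, (2R)-2-(chloromethyl)oxirane | ClC[C@H]1CO1 | starting material
4 | N,N-dimethylhydrazone of (6R)-7-chloro-6-hydroxy-2,4-dimethylheptan-3-one | ClC[C@H](O)CC(C)C(=NN(C)C)C(C)C | intermediate
5 | (6R)-7-chloro-6-hydroxy-2,4-dimethylheptan-3-one (C4 epimers) | ClC[C@H](O)CC(C)C(=O)C(C)C | intermediate
6 | (6R)-7-chloro-2,4-dimethyl-6-[(triisopropylsilyl)oxy]heptan-3-one (C4 epimers) | ClC[C@H](O[Si](C(C)C)(C(C)C)C(C)C)CC(C)C(=O)C(C)C | intermediate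
7 | (4R)-2,2,6-trimethyl-4-[(triisopropylsilyl)oxy]cyclohexan-1-one (C6 epimers) | CC1C(=O)C(C)(C)C[C@H](O[Si](C(C)C)(C(C)C)C(C)C)C1 | intermediate
8 | (4R)-2,6,6-trimethyl-4-[(triisopropylsilyl)oxy]cyclohex-1-en-1-yl trifluoromethanesulfonate | CC1=C(OS(=O)(=O)C(F)(F)F)C(C)(C)C[C@H](O[Si](C(C)C)(C(C)C)C(C)C)C1 | intermediate
9 | (2E)-3-methylpent-2-en-4-yn-1-ol | C#C/C(C)=C/CO | starting material
10 | (2E)-3-methyl-5-{(4R)-2,6,6-trimethyl-4-[(triisopropylsilyl)oxy]cyclohex-1-en-1-yl}pent-2-en-4-yn-1-ol | CC1=C(C#C/C(C)=C/CO)C(C)(C)C[C@H](O[Si](C(C)C)(C(C)C)C(C)C)C1 | intermediate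
11 | allylic bromide of 10 | CC1=C(C#C/C(C)=C/CBr)C(C)(C)C[C@H](O[Si](C(C)C)(C(C)C)C(C)C)C1 | intermediate
12 | C15 triphenylphosphonium bromide | CC1=C(C#C/C(C)=C/C[P+](c2ccccc2)(c2ccccc2)c2ccccc2)C(C)(C)C[C@H](O[Si](C(C)C)(C(C)C)C(C)C)C1.[Br-] | intermediate
13 | (2E,4E,6E)-2,7-dimethylocta-2,4,6-trienedial | O=C/C(C)=C/C=C/C=C(\C)C=O | starting material
14 | C25 aldehyde, (2E,4E,6E,8E,10E)-2,7,11-trimethyl-13-{(4R)-2,6,6-trimethyl-4-[(triisopropylsilyl)oxy]cyclohex-1-en-1-yl}trideca-2,4,6,8,10-pentaen-12-ynal | CC1=C(C#C/C(C)=C/C=C/C(C)=C/C=C/C=C(\C)C=O)C(C)(C)C[C@H](O[Si](C(C)C)(C(C)C)C(C)C)C1 | intermediate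
15 | methyl (4R)-2,6,6-trimethyl-4-[(triisopropylsilyl)oxy]cyclohex-1-ene-1-carboxylate | CC1=C(C(=O)OC)C(C)(C)C[C@H](O[Si](C(C)C)(C(C)C)C(C)C)C1 | intermediate
16 | {(4R)-2,6,6-trimethyl-4-[(triisopropylsilyl)oxy]cyclohex-1-en-1-yl}methanol | CC1=C(CO)C(C)(C)C[C@H](O[Si](C(C)C)(C(C)C)C(C)C)C1 | intermediate
17 | {(1R,4S,6R)-2,2,6-trimethyl-4-[(triisopropylsilyl)oxy]-7-oxabicyclo[4.1.0]heptan-1-yl}methanol | OC[C@@]12O[C@]1(C)C[C@@H](O[Si](C(C)C)(C(C)C)C(C)C)CC2(C)C | intermediate
18 | (1S,4S,6R)-2,2,6-trimethyl-4-[(triisopropylsilyl)oxy]-7-oxabicyclo[4.1.0]heptane-1-carbaldehyde | O=C[C@@]12O[C@]1(C)C[C@@H](O[Si](C(C)C)(C(C)C)C(C)C)CC2(C)C | intermediate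
19 | (1S,4S,6R)-1-ethenyl-2,2,6-trimethyl-4-[(triisopropylsilyl)oxy]-7-oxabicyclo[4.1.0]heptane | C=C[C@@]12O[C@]1(C)C[C@@H](O[Si](C(C)C)(C(C)C)C(C)C)CC2(C)C | intermediate
20 | B-alkyl-9-borabicyclo[3.3.1]nonane adduct of 19 | C(C[C@@]12O[C@]1(C)C[C@@H](O[Si](C(C)C)(C(C)C)C(C)C)CC2(C)C)B3C4CCCC3CCC4 | intermediate
21 | 2-{(1S,4S,6R)-2,2,6-trimethyl-4-[(triisopropylsilyl)oxy]-7-oxabicyclo[4.1.0]heptan-1-yl}ethan-1-ol | OCC[C@@]12O[C@]1(C)C[C@@H](O[Si](C(C)C)(C(C)C)C(C)C)CC2(C)C | intermediate
22 | 2-{(1S,4S,6R)-2,2,6-trimethyl-4-[(triisopropylsilyl)oxy]-7-oxabicyclo[4.1.0]heptan-1-yl}acetaldehyde | O=CC[C@@]12O[C@]1(C)C[C@@H](O[Si](C(C)C)(C(C)C)C(C)C)CC2(C)C | intermediate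
23 | but-2-yn-1-ol | CC#CCO | starting material
24 | (but-2-yn-1-yloxy)(tert-butyl)dimethylsilane | CC#CCO[Si](C)(C)C(C)(C)C | intermediate
25 | (E)-alkenylzirconocene chloride from 24 (zirconium on the methyl-bearing carbon) | C/C(=C\CO[Si](C)(C)C(C)(C)C)[Zr](Cl)(C1C=CC=C1)C1C=CC=C1 | intermediate
26 | tert-butyl{[(2E)-3-iodobut-2-en-1-yl]oxy}dimethylsilane | C/C(I)=C\CO[Si](C)(C)C(C)(C)C | intermediate
27 | (2E)-1-bromo-3-iodobut-2-ene | C/C(I)=C\CBr | intermediate
28 | diethyl [(2E)-3-iodobut-2-en-1-yl]phosphonate | C/C(I)=C\CP(=O)(OCC)OCC | intermediate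
29 | diethyl [(2E)-4-hydroxy-3-methyl-5-{(1S,4S,6R)-2,2,6-trimethyl-4-[(triisopropylsilyl)oxy]-7-oxabicyclo[4.1.0]heptan-1-yl}pent-2-en-1-yl]phosphonate (carbinol epimers) | CCOP(=O)(OCC)C/C=C(\C)C(O)C[C@@]12O[C@]1(C)C[C@@H](O[Si](C(C)C)(C(C)C)C(C)C)CC2(C)C | intermediate
30 | (3S,5R,6S,3'R)-5,6-epoxy-3,3'-bis[(triisopropylsilyl)oxy]-7',8'-didehydro-5,6,7,8-tetrahydro-β,β-caroten-8-ol (C8 epimers) | CC1=C(C#C/C(C)=C/C=C/C(C)=C/C=C/C=C(C)/C=C/C=C(\C)C(O)C[C@@]23O[C@]2(C)C[C@@H](O[Si](C(C)C)(C(C)C)C(C)C)CC3(C)C)C(C)(C)C[C@H](O[Si](C(C)C)(C(C)C)C(C)C)C1 | intermediate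
31 | (3S,5R,6S,3'R)-5,6-epoxy-7',8'-didehydro-5,6,7,8-tetrahydro-β,β-carotene-3,8,3'-triol (C8 epimers) | CC1=C(C#C/C(C)=C/C=C/C(C)=C/C=C/C=C(C)/C=C/C=C(\C)C(O)C[C@@]23O[C@]2(C)C[C@@H](O)CC3(C)C)C(C)(C)C[C@H](O)C1 | intermediate
32 | halocynthiaxanthin | CC1=C(C#C/C(C)=C/C=C/C(C)=C/C=C/C=C(C)/C=C/C=C(\C)C(=O)C[C@@]23O[C@]2(C)C[C@@H](O)CC3(C)C)C(C)(C)C[C@H](O)C1 | target

**Step count**
Total: 22 steps. Longest linear sequence: 15 steps (1–4, 8–14, 19–22).

**Steps most likely to fail**

Step 4. The enolate may close through oxygen to a cyclic enol ether, or the C5' enolate may close a cyclobutane. The fallback changes the nucleophile to an aza-enolate, which alkylates at carbon only. It sets out from hydrazone 4, isolated after a neutral work-up instead of being hydrolysed. Silylation (TIPSOTf, 2,6-lutidine) should give the silylated hydrazone F1. Metalation at the isopropyl methine with LiN(iPr)2 in THF at 0 °C and 6-exo-tet displacement of chloride should give the cyclic hydrazone F2. Aqueous oxalic acid then releases ketone 7, now isolated, and a separate triflation (LiN(iPr)2, PhNTf2) returns to the route at 8.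

Step 13. The borane may deliver hydride to the vinyl epoxide in the SN2' sense and open the oxirane, or the tetrasubstituted epoxide may rearrange on the boron Lewis acid. The fallback avoids boranes and sets out from epoxy aldehyde 18. Ohira–Bestmann alkynylation (dimethyl (1-diazo-2-oxopropyl)phosphonate, K2CO3, MeOH) should give the epoxy alkyne F3, which is safe because 18 has no α-hydrogen. Ruthenium-catalysed anti-Markovnikov hydration of the terminal alkyne (CpRu(MeCN)3PF6 with a bipyridine ligand, aqueous acetone) should give aldehyde 22 directly. It returns to the route at 22 and replaces steps 12–14.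

Step 20. The dianion may add sluggishly to the deactivated C25 polyenal, E/Z control at C11=C12 may be poor, or the C9=C10 geometry may erode through the delocalised allyl anion. The fallback reverses the order of the two olefinations and sets out from 29 and 13. Horner–Wadsworth–Emmons reaction of 29 with an excess of the more electrophilic dialdehyde 13 should give the epoxy-half hydroxy aldehyde F4. Wittig reaction of F4 with the ylide from 12 (NaOMe, then thermal isomerisation) then forms C11'=C12' and returns to the route at 30.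

**Further compounds**
F1 | step 4 | N,N-dimethylhydrazone of (6R)-7-chloro-2,4-dimethyl-6-[(triisopropylsilyl)oxy]heptan-3-one | ClC[C@H](O[Si](C(C)C)(C(C)C)C(C)C)CC(C)C(=NN(C)C)C(C)C
F2 | step 4 | N,N-dimethylhydrazone of (4R)-2,2,6-trimethyl-4-[(triisopropylsilyl)oxy]cyclohexan-1-one | CC1C(=NN(C)C)C(C)(C)C[C@H](O[Si](C(C)C)(C(C)C)C(C)C)C1
F3 | step 13 | (1R,4S,6R)-1-ethynyl-2,2,6-trimethyl-4-[(triisopropylsilyl)oxy]-7-oxabicyclo[4.1.0]heptane | C#C[C@@]12O[C@]1(C)C[C@@H](O[Si](C(C)C)(C(C)C)C(C)C)CC2(C)C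
F4 | step 20 | (2E,4E,6E,8E,10E)-12-hydroxy-2,7,11-trimethyl-13-{(1S,4S,6R)-2,2,6-trimethyl-4-[(triisopropylsilyl)oxy]-7-oxabicyclo[4.1.0]heptan-1-yl}trideca-2,4,6,8,10-pentaenal (carbinol epimers) | O=C/C(C)=C/C=C/C=C(C)/C=C/C=C(\C)C(O)C[C@@]12O[C@]1(C)C[C@@H](O[Si](C(C)C)(C(C)C)C(C)C)CC2(C)C
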